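## Retrosynthetic overview

1. The (E)-enol ester C–O bond is made last but one, from an (E)-alkenyltrifluoroborate and 3-methylbut-2-enoic acid (copper, O2). The alkenylboron comes from a C7 aldehyde, and the methyl ketone stays masked as a dioxolane until the final step.
2. C4–OH comes from a C4–Si bond (Tamao oxidation, retention); C6–CH3 comes from C6–CHO.
3. Key step: the cyclohexene ring is closed by a Diels–Alder reaction of a (Z,Z)-3,4-bis(alkylidene)oxolane with 2-(4-methylpent-3-enyl)acrolein. C4, C6 and C7 are set together under control of C1. This replaces the usual plan of elaborating a conjugate-addition-derived cyclohexenone and closing the ether by oxa-Michael addition.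
4. The diene comes from a 1,6-diyne ether by palladium-catalysed reductive cyclisation. The oxolane ring is formed first, the cyclohexene ring second.
5. C1 comes from asymmetric transfer hydrogenation of an ynone; it is the only stereocentre made with a chiral reagent.

Assumption: 2-benzofuran numbering is used (C1 carries the 2-oxopropyl group, then O2, C3, C3a, C4 carbinol, C5, C6 quaternary, C7, C7a); the given SMILES then reads (1S,4S,6S,7R) with an E enol ester, and C4–OH, C6–CH3 and the C7 side chain are all cis, trans to the C1 side chain.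

## Route

Step 1
Reactants: 1 methallyl alcohol (2-methylprop-2-en-1-ol); 2 prenyl bromide (1-bromo-3-methylbut-2-ene)
Product: 3 dienol 6-methyl-2-methylidenehept-5-en-1-ol
Conditions: n-BuLi (2.2 equiv), TMEDA, Et2O, 0 to 25 °C; then 2, −78 to 25 °C; H2O
Reagents that add atoms: none
Why: Allylic lithiation gives the symmetrical methallyl alcohol dianion, which is C-alkylated by the primary allylic bromide (SN2 alkylation of an allyl anion).

Step 2
Reactants: 3 dienol
Product: 4 enal 6-methyl-2-methylidenehept-5-enal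
Conditions: TEMPO (10 mol %), PhI(OAc)2 (1.1 equiv), CH2Cl2, 25 °C; used fresh
Reagents that add atoms: none
Why: Oxoammonium (TEMPO/PhI(OAc)2) oxidation of a primary allylic alcohol stops cleanly at the 2-alkylacrolein.

Step 3
Reactants: 5 ethyl (2-methyl-1,3-dioxolan-2-yl)acetate
Product: 6 Weinreb amide N-methoxy-N-methyl-2-(2-methyl-1,3-dioxolan-2-yl)acetamide
Conditions: MeNHOMe·HCl, i-PrMgCl, THF, −20 to 0 °C
Reagents that add atoms: N,O-dimethylhydroxylamine hydrochloride, CNOC.Cl
Why: Aminolysis of the ester by the magnesium amide gives the Weinreb amide (Weinreb amide synthesis), with the ketone of the future 2-oxopropyl group already protected.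

Step 4
Reactants: 6 Weinreb amide; 7 tert-butyl(dimethyl)(prop-2-yn-1-yloxy)silane
Product: 8 ynone 5-(TBS-oxy)-1-(2-methyl-1,3-dioxolan-2-yl)pent-3-yn-2-one
Conditions: 7, n-BuLi, THF, −78 °C; then 6, −78 to 0 °C; H2O
Reagents that add atoms: none
Why: Acylation of the lithium acetylide by the Weinreb amide stops at the ketone because the chelated tetrahedral adduct survives until work-up (Weinreb ketone synthesis).

Step 5
Reactants: 8 ynone
Product: 9 propargylic alcohol (2S)-5-(TBS-oxy)-1-(2-methyl-1,3-dioxolan-2-yl)pent-3-yn-2-ol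
Conditions: Ru[(S,S)-TsDPEN](p-cymene) (1 mol %), i-PrOH, 25 °C
Reagents that add atoms: none
Why: Noyori asymmetric transfer hydrogenation of an alkynyl ketone, in which the alkyne takes the aryl-like position so the (S,S)-ligand delivers hydride to give the (S)-carbinol (future C1; sense by analogy, checked by Mosher esters).

Step 6
Reactants: 9 propargylic alcohol; 10 propargyl bromide (3-bromoprop-1-yne)
Product: 11 diyne ether tert-butyl(dimethyl){[(4S)-5-(2-methyl-1,3-dioxolan-2-yl)-4-(prop-2-yn-1-yloxy)pent-2-yn-1-yl]oxy}silane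
Conditions: NaH, Bu4NI (cat.), THF, 0 to 25 °C
Reagents that add atoms: none
Why: Williamson etherification of the sodium alkoxide with a primary propargylic bromide leaves the C1 centre untouched.

Step 7
Reactants: 11 diyne ether
Product: 13 tert-butoxy(dimethyl)silyl diyne, via chlorosilane 12 (not isolated)
Conditions: n-BuLi (1.0 equiv), THF, −78 °C; Me2SiCl2 (5 equiv), −78 to 25 °C, volatiles removed; then t-BuOH, Et3N, DMAP (cat.), CH2Cl2, 25 °C
Reagents that add atoms: dichlorodimethylsilane, C[Si](C)(Cl)Cl; 2-methylpropan-2-ol, CC(C)(C)O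
Why: C-silylation of the terminal acetylide followed by alcoholysis of the Si–Cl bond installs a hydrolytically robust alkoxysilane that will later be the C4 hydroxyl (masked-hydroxyl silicon group).

Step 8
Reactants: 13 silyl diyne
Product: 14 diene (2S,3Z,4Z)-3,4-bis(alkylidene)oxolane
Conditions: Pd2(dba)3·CHCl3 (2.5 mol %), P(o-tol)3 (10 mol %), AcOH (2 equiv), Et3SiH (5 equiv), PhMe, 25 °C; filtered through neutral alumina and used at once
Reagents that add atoms: none
Why: Palladium hydride reductive diyne cyclisation (syn hydropalladation, 5-exo-dig syn carbopalladation of the silylalkyne, Si–H reduction of the vinyl–Pd bond with retention) closes the oxolane and places both substituents on the outside of an s-cis-locked diene.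

Step 9
Reactants: 14 diene; 4 enal
Product: 15 Diels–Alder aldehyde (1S,4S,6R,7S)-hexahydro-2-benzofuran-6-carbaldehyde
Conditions: 4 (2 equiv), Me2AlCl (0.25 equiv), CH2Cl2, −78 to −30 °C
Reagents that add atoms: none
Why: Lewis-acid Diels–Alder reaction in which the enal CH2 bonds to the silyl-bearing terminus (ortho to the alkyl terminus, quaternary carbon away from silicon), the Al-bound formyl group is endo and the dienophile comes anti to the C1 side chain, so the two outside groups and the formyl group end up all-cis and trans to the C1 chain, setting C4, C6 and C7 at once.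

Step 10
Reactants: 15 Diels–Alder aldehyde
Product: 16 tosylhydrazone of 15
Conditions: TsNHNH2 (1.2 equiv), MgSO4, THF, 25 °C
Reagents that add atoms: 4-methylbenzenesulfonohydrazide, Cc1ccc(cc1)S(=O)(=O)NN
Why: Condensation of the unhindered aldehyde carbonyl gives the hydrazone without touching any stereocentre (the aldehyde has no α-hydrogen).

Step 11
Reactants: 16 tosylhydrazone
Product: 17 C6-methyl silane
Conditions: catecholborane (3 equiv), CHCl3, 0 °C; then NaOAc·3H2O, 60 °C
Reagents that add atoms: none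
Why: Kabalka reduction (hydroboration of C=N, loss of sulfinate, then N2 from the alkyldiazene) turns the quaternary formyl group into the C6 methyl group under neutral conditions that spare the ketal, silyl ether and allylsilane.

Step 12
Reactants: 17 C6-methyl silane
Product: 18 diol (1S,4S,6S,7R)-7-(hydroxymethyl)-hexahydro-2-benzofuran-4-ol
Conditions: 30 % H2O2, KHCO3, Bu4NF, THF/MeOH, 0 to 45 °C
Reagents that add atoms: hydrogen peroxide, OO
Why: Tamao oxidation (fluoride-activated peroxide attack at silicon and 1,2-shift of C4 from Si to O with retention) gives the C4 alcohol on the face fixed in step 9, while fluoride also removes the primary TBS group.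

Step 13
Reactants: 18 diol
Product: 19 bis(triethylsilyl) ether of 18
Conditions: Et3SiCl, imidazole, DMAP (cat.), DMF, 25 °C
Reagents that add atoms: chlorotriethylsilane, CC[Si](Cl)(CC)CC
Why: Silylation of both hydroxyls covers the C4 alcohol so that the cis-disposed C7 formyl group made next cannot close to a bridged lactol and over-oxidise.

Step 14
Reactants: 19 bis(triethylsilyl) ether
Product: 20 aldehyde (1S,4S,6S,7R)-4-(triethylsilyloxy)-hexahydro-2-benzofuran-7-carbaldehyde
Conditions: (COCl)2, DMSO, CH2Cl2, −78 to −40 °C; then Et3N, −78 to 0 °C; used crude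
Reagents that add atoms: none
Why: Swern conditions cleave and oxidise a primary triethylsilyl ether directly to the aldehyde while the secondary silyl ether stays, and the cold short base contact avoids epimerising the allylic C7–H.

Step 15
Reactants: 20 aldehyde
Product: 21 (E)-alkenyl pinacol boronate
Conditions: Cl2CHB(pin), CrCl2, LiI, THF, 25 °C
Reagents that add atoms: 2-(dichloromethyl)-4,4,5,5-tetramethyl-1,3,2-dioxaborolane, ClC(Cl)B1OC(C)(C)C(C)(C)O1
Why: Takai–Utimoto olefination with a geminal dichromium boryl carbenoid homologates the hindered aldehyde to the (E)-alkenylboronate with high E selectivity under non-basic conditions.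

Step 16
Reactants: 21 alkenyl pinacol boronate
Product: 22 potassium (E)-alkenyltrifluoroborate with free C4 hydroxyl
Conditions: KHF2, MeOH/H2O, 25 °C
Reagents that add atoms: potassium hydrogen difluoride, F.[F-].[K+]
Why: Bifluoride exchanges pinacol for fluoride at boron and at the same time cleaves the triethylsilyl ether, neither of which affects the alkene geometry.

Step 17
Reactants: 22 alkenyltrifluoroborate; 23 3-methylbut-2-enoic acid
Product: 24 enol ester ketal
Conditions: 23 (3 equiv), CuBr (20 mol %), DMAP (40 mol %), 4 Å MS, O2 (1 atm), CH2Cl2, 35 °C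
Reagents that add atoms: none
Why: Copper-catalysed oxidative C–O coupling of an alkenyltrifluoroborate with a carboxylic acid (Chan–Lam–Evans type) is stereoretentive at the alkene and gives the (E)-enol ester, the carboxylate reacting much faster than the hindered C4 alcohol.

Step 18
Reactants: 24 enol ester ketal
Product: 25 target, (E)-2-[(1S,4S,6S,7R)-4-hydroxy-6-methyl-6-(4-methylpent-3-en-1-yl)-1-(2-oxopropyl)-1,3,4,5,6,7-hexahydro-2-benzofuran-7-yl]ethenyl 3-methylbut-2-enoate
Conditions: PPTS (0.3 equiv), acetone/H2O 10:1, 40 °C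
Reagents that add atoms: water, O
Why: Mild acid hydrolysis of the dioxolane frees the ketone only at the end, so C1 (a β-alkoxy ketone centre that could epimerise by retro-oxa-Michael reaction under base) is never exposed to base.

## Compound list

1 | 2-methylprop-2-en-1-ol | CC(=C)CO | starting material
2 | 1-bromo-3-methylbut-2-ene | CC(C)=CCBr | starting material
3 | 6-methyl-2-methylidenehept-5-en-1-ol | CC(C)=CCCC(=C)CO | intermediate
4 | 6-methyl-2-methylidenehept-5-enal | CC(C)=CCCC(=C)C=O | intermediate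
5 | ethyl (2-methyl-1,3-dioxolan-2-yl)acetate | CCOC(=O)CC1(C)OCCO1 | starting material
6 | N-methoxy-N-methyl-2-(2-methyl-1,3-dioxolan-2-yl)acetamide | CON(C)C(=O)CC1(C)OCCO1 | intermediate
7 | tert-butyl(dimethyl)(prop-2-yn-1-yloxy)silane | C#CCO[Si](C)(C)C(C)(C)C | starting material
8 | 5-{[tert-butyl(dimethyl)silyl]oxy}-1-(2-methyl-1,3-dioxolan-2-yl)pent-3-yn-2-one | CC1(CC(=O)C#CCO[Si](C)(C)C(C)(C)C)OCCO1 | intermediate
9 | (2S)-5-{[tert-butyl(dimethyl)silyl]oxy}-1-(2-methyl-1,3-dioxolan-2-yl)pent-3-yn-2-ol | CC1(C[C@H](O)C#CCO[Si](C)(C)C(C)(C)C)OCCO1 | intermediate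
10 | 3-bromoprop-1-yne | C#CCBr | starting material
11 | tert-butyl(dimethyl){[(4S)-5-(2-methyl-1,3-dioxolan-2-yl)-4-(prop-2-yn-1-yloxy)pent-2-yn-1-yl]oxy}silane | CC1(C[C@H](OCC#C)C#CCO[Si](C)(C)C(C)(C)C)OCCO1 | intermediate
12 | {3-[((2S)-5-{[tert-butyl(dimethyl)silyl]oxy}-1-(2-methyl-1,3-dioxolan-2-yl)pent-3-yn-2-yl)oxy]prop-1-yn-1-yl}(chloro)dimethylsilane | CC1(C[C@H](OCC#C[Si](C)(C)Cl)C#CCO[Si](C)(C)C(C)(C)C)OCCO1 | intermediate
13 | tert-butoxy{3-[((2S)-5-{[tert-butyl(dimethyl)silyl]oxy}-1-(2-methyl-1,3-dioxolan-2-yl)pent-3-yn-2-yl)oxy]prop-1-yn-1-yl}dimethylsilane | CC1(C[C@H](OCC#C[Si](C)(C)OC(C)(C)C)C#CCO[Si](C)(C)C(C)(C)C)OCCO1 | intermediate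
14 | (2S,3Z,4Z)-4-{[tert-butoxy(dimethyl)silyl]methylidene}-3-(2-{[tert-butyl(dimethyl)silyl]oxy}ethylidene)-2-[(2-methyl-1,3-dioxolan-2-yl)methyl]oxolane | CC3(OCCO3)C[C@@H]1OC/C(=C\[Si](C)(C)OC(C)(C)C)/C1=C/CO[Si](C)(C)C(C)(C)C | intermediate
15 | (1S,4S,6R,7S)-4-[tert-butoxy(dimethyl)silyl]-7-({[tert-butyl(dimethyl)silyl]oxy}methyl)-1-[(2-methyl-1,3-dioxolan-2-yl)methyl]-6-(4-methylpent-3-en-1-yl)-1,3,4,5,6,7-hexahydro-2-benzofuran-6-carbaldehyde | CC3(OCCO3)C[C@@H]1OCC2=C1[C@H](CO[Si](C)(C)C(C)(C)C)[C@@](C=O)(CCC=C(C)C)C[C@@H]2[Si](C)(C)OC(C)(C)C | intermediate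
16 | N'-[(E)-{(1S,4S,6R,7R)-4-[tert-butoxy(dimethyl)silyl]-7-({[tert-butyl(dimethyl)silyl]oxy}methyl)-1-[(2-methyl-1,3-dioxolan-2-yl)methyl]-6-(4-methylpent-3-en-1-yl)-1,3,4,5,6,7-hexahydro-2-benzofuran-6-yl}methylidene]-4-methylbenzenesulfonohydrazide | CC3(OCCO3)C[C@@H]1OCC2=C1[C@H](CO[Si](C)(C)C(C)(C)C)[C@@](/C=N/NS(=O)(=O)c4ccc(C)cc4)(CCC=C(C)C)C[C@@H]2[Si](C)(C)OC(C)(C)C | intermediate
17 | tert-butoxy{(1S,4S,6S,7R)-7-({[tert-butyl(dimethyl)silyl]oxy}methyl)-6-methyl-1-[(2-methyl-1,3-dioxolan-2-yl)methyl]-6-(4-methylpent-3-en-1-yl)-1,3,4,5,6,7-hexahydro-2-benzofuran-4-yl}dimethylsilane | CC3(OCCO3)C[C@@H]1OCC2=C1[C@H](CO[Si](C)(C)C(C)(C)C)[C@@](C)(CCC=C(C)C)C[C@@H]2[Si](C)(C)OC(C)(C)C | intermediate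
18 | (1S,4S,6S,7R)-7-(hydroxymethyl)-6-methyl-1-[(2-methyl-1,3-dioxolan-2-yl)methyl]-6-(4-methylpent-3-en-1-yl)-1,3,4,5,6,7-hexahydro-2-benzofuran-4-ol | CC3(OCCO3)C[C@@H]1OCC2=C1[C@H](CO)[C@@](C)(CCC=C(C)C)C[C@@H]2O | intermediate
19 | triethyl{[(1S,4S,6S,7R)-6-methyl-1-[(2-methyl-1,3-dioxolan-2-yl)methyl]-6-(4-methylpent-3-en-1-yl)-7-{[(triethylsilyl)oxy]methyl}-1,3,4,5,6,7-hexahydro-2-benzofuran-4-yl]oxy}silane | CC3(OCCO3)C[C@@H]1OCC2=C1[C@H](CO[Si](CC)(CC)CC)[C@@](C)(CCC=C(C)C)C[C@@H]2O[Si](CC)(CC)CC | intermediate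
20 | (1S,4S,6S,7R)-6-methyl-1-[(2-methyl-1,3-dioxolan-2-yl)methyl]-6-(4-methylpent-3-en-1-yl)-4-[(triethylsilyl)oxy]-1,3,4,5,6,7-hexahydro-2-benzofuran-7-carbaldehyde | CC3(OCCO3)C[C@@H]1OCC2=C1[C@H](C=O)[C@@](C)(CCC=C(C)C)C[C@@H]2O[Si](CC)(CC)CC | intermediate
21 | triethyl{[(1S,4S,6S,7R)-6-methyl-1-[(2-methyl-1,3-dioxolan-2-yl)methyl]-6-(4-methylpent-3-en-1-yl)-7-[(E)-2-(4,4,5,5-tetramethyl-1,3,2-dioxaborolan-2-yl)ethenyl]-1,3,4,5,6,7-hexahydro-2-benzofuran-4-yl]oxy}silane | CC3(OCCO3)C[C@@H]1OCC2=C1[C@H](/C=C/B4OC(C)(C)C(C)(C)O4)[C@@](C)(CCC=C(C)C)C[C@@H]2O[Si](CC)(CC)CC | intermediate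
22 | potassium trifluoro{(E)-2-[(1S,4S,6S,7R)-4-hydroxy-6-methyl-1-[(2-methyl-1,3-dioxolan-2-yl)methyl]-6-(4-methylpent-3-en-1-yl)-1,3,4,5,6,7-hexahydro-2-benzofuran-7-yl]ethenyl}borate | CC3(OCCO3)C[C@@H]1OCC2=C1[C@H](/C=C/[B-](F)(F)F)[C@@](C)(CCC=C(C)C)C[C@@H]2O.[K+] | intermediate
23 | 3-methylbut-2-enoic acid | CC(C)=CC(=O)O | starting material
24 | (E)-2-[(1S,4S,6S,7R)-4-hydroxy-6-methyl-1-[(2-methyl-1,3-dioxolan-2-yl)methyl]-6-(4-methylpent-3-en-1-yl)-1,3,4,5,6,7-hexahydro-2-benzofuran-7-yl]ethenyl 3-methylbut-2-enoate | CC3(OCCO3)C[C@@H]1OCC2=C1[C@H](/C=C/OC(=O)C=C(C)C)[C@@](C)(CCC=C(C)C)C[C@@H]2O | intermediate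
25 | (E)-2-[(1S,4S,6S,7R)-4-hydroxy-6-methyl-6-(4-methylpent-3-en-1-yl)-1-(2-oxopropyl)-1,3,4,5,6,7-hexahydro-2-benzofuran-7-yl]ethenyl 3-methylbut-2-enoate | CC(=O)C[C@@H]1OCC2=C1[C@H](/C=C/OC(=O)C=C(C)C)[C@@](C)(CCC=C(C)C)C[C@@H]2O | target

## Step count and risk

Total step count: 18. Longest linear sequence: 16 steps (5 to 25, steps 3–18); the dienophile branch (steps 1–2) joins at step 9.

The three steps most likely to fail:

Step 8 (reductive diyne cyclisation). The diene may form sluggishly from the hindered silylalkyne or drift toward the aromatic 3,4-disubstituted furan under palladium hydride. The fallback sets out from 13 and replaces the hydrogen transfer by a tin transfer: Bu3SnH with Pd2(dba)3 in THF at 0 °C effects hydrostannylative cyclisation to the vinylstannane diene (2S,3E,4Z)-4-{[tert-butoxy(dimethyl)silyl]methylidene}-3-[2-{[tert-butyl(dimethyl)silyl]oxy}-1-(tributylstannyl)ethylidene]-2-[(2-methyl-1,3-dioxolan-2-yl)methyl]oxolane F1, with tin on the inside position. Stereoretentive protodestannylation with one equivalent of HCl in Et2O at −78 °C then returns to 14.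

Step 9 (Diels–Alder reaction). The 2-alkylacrolein may react slowly at the substituted diene terminus or give poor endo control. Coordination of aluminium to the ketal could also erode the anti facial preference. The fallback sets out from 14 and moves the making of the quaternary centre out of the cycloaddition. The small dienophile methyl acrylate (PhMe, 40 °C) gives the ester adduct methyl (1S,4S,7R)-4-[tert-butoxy(dimethyl)silyl]-7-({[tert-butyl(dimethyl)silyl]oxy}methyl)-1-[(2-methyl-1,3-dioxolan-2-yl)methyl]-1,3,4,5,6,7-hexahydro-2-benzofuran-6-carboxylate F2 as a C6 epimer mixture. The enolate (LiN(i-Pr)2, THF/DMPU, −78 °C) is alkylated by 5-iodo-2-methylpent-2-ene on the face anti to the C7 and C4 groups to give the quaternary ester methyl (1S,4S,6R,7S)-4-[tert-butoxy(dimethyl)silyl]-7-({[tert-butyl(dimethyl)silyl]oxy}methyl)-1-[(2-methyl-1,3-dioxolan-2-yl)methyl]-6-(4-methylpent-3-en-1-yl)-1,3,4,5,6,7-hexahydro-2-benzofuran-6-carboxylate F3. Reduction with i-Bu2AlH at −78 °C returns to 15.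

Step 17 (copper-mediated enol esterification). The free C4 hydroxyl, the acyl-donor character of the product and protodeboronation may all cut the yield. The fallback sets out from 20 and makes the C–O bond from an electrophilic alkene partner instead. Takai iodo-olefination (CrCl2, CHI3, THF, 0 °C) gives the vinyl iodide triethyl{[(1S,4S,6S,7R)-7-[(E)-2-iodoethenyl]-6-methyl-1-[(2-methyl-1,3-dioxolan-2-yl)methyl]-6-(4-methylpent-3-en-1-yl)-1,3,4,5,6,7-hexahydro-2-benzofuran-4-yl]oxy}silane F4. Ullmann-type coupling with 23 (CuI, 3,4,7,8-tetramethyl-1,10-phenanthroline, Cs2CO3, PhMe, 80 °C; by analogy with copper-catalysed C–N and C–O couplings of vinyl iodides) gives the silyl-protected enol ester (E)-2-[(1S,4S,6S,7R)-6-methyl-1-[(2-methyl-1,3-dioxolan-2-yl)methyl]-6-(4-methylpent-3-en-1-yl)-4-[(triethylsilyl)oxy]-1,3,4,5,6,7-hexahydro-2-benzofuran-7-yl]ethenyl 3-methylbut-2-enoate F5. PPTS in acetone/H2O removes the silyl ether and the ketal together and comes back to the route at 25.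

## Further compounds

F1 | step 8 | (2S,3E,4Z)-4-{[tert-butoxy(dimethyl)silyl]methylidene}-3-[2-{[tert-butyl(dimethyl)silyl]oxy}-1-(tributylstannyl)ethylidene]-2-[(2-methyl-1,3-dioxolan-2-yl)methyl]oxolane | CC3(OCCO3)C[C@@H]1OC/C(=C\[Si](C)(C)OC(C)(C)C)/C1=C(/CO[Si](C)(C)C(C)(C)C)[Sn](CCCC)(CCCC)CCCC
F2 | step 9 | methyl (1S,4S,7R)-4-[tert-butoxy(dimethyl)silyl]-7-({[tert-butyl(dimethyl)silyl]oxy}methyl)-1-[(2-methyl-1,3-dioxolan-2-yl)methyl]-1,3,4,5,6,7-hexahydro-2-benzofuran-6-carboxylate (C6 epimer mixture) | CC3(OCCO3)C[C@@H]1OCC2=C1[C@H](CO[Si](C)(C)C(C)(C)C)C(C(=O)OC)C[C@@H]2[Si](C)(C)OC(C)(C)C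
F3 | step 9 | methyl (1S,4S,6R,7S)-4-[tert-butoxy(dimethyl)silyl]-7-({[tert-butyl(dimethyl)silyl]oxy}methyl)-1-[(2-methyl-1,3-dioxolan-2-yl)methyl]-6-(4-methylpent-3-en-1-yl)-1,3,4,5,6,7-hexahydro-2-benzofuran-6-carboxylate | CC3(OCCO3)C[C@@H]1OCC2=C1[C@H](CO[Si](C)(C)C(C)(C)C)[C@@](C(=O)OC)(CCC=C(C)C)C[C@@H]2[Si](C)(C)OC(C)(C)C
F4 | step 17 | triethyl{[(1S,4S,6S,7R)-7-[(E)-2-iodoethenyl]-6-methyl-1-[(2-methyl-1,3-dioxolan-2-yl)methyl]-6-(4-methylpent-3-en-1-yl)-1,3,4,5,6,7-hexahydro-2-benzofuran-4-yl]oxy}silane | CC3(OCCO3)C[C@@H]1OCC2=C1[C@H](/C=C/I)[C@@](C)(CCC=C(C)C)C[C@@H]2O[Si](CC)(CC)CC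
F5 | step 17 | (E)-2-[(1S,4S,6S,7R)-6-methyl-1-[(2-methyl-1,3-dioxolan-2-yl)methyl]-6-(4-methylpent-3-en-1-yl)-4-[(triethylsilyl)oxy]-1,3,4,5,6,7-hexahydro-2-benzofuran-7-yl]ethenyl 3-methylbut-2-enoate | CC3(OCCO3)C[C@@H]1OCC2=C1[C@H](/C=C/OC(=O)C=C(C)C)[C@@](C)(CCC=C(C)C)C[C@@H]2O[Si](CC)(CC)CC
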